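**Plan**
- Retrosynthesis: after debenzylation, the lower C-3 carbinol goes back to a flavan-3-one; the lower pyran is cut at O-1–C-2 and C-4–C-4a (a phenol plus a cinnamaldehyde); the dihydrobenzofuran is cut at its O–aryl bond; the methine–aryl bond leads back to C-2 of (+)-catechin.
- Forward: ring C of tetra-O-benzyl-(+)-catechin is opened at C-2 by a silyl-protected phloroglucinol ether, the freed phenol is exchanged (as its triflate) for the C-3 oxygen to close the dihydrobenzofuran, and the lower pyran is annulated last onto the unmasked phenol.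
- Enabling feature: in the lower ring A the pyran oxygen (on C-8a) is para to the methine-bearing C-6, and C-5/C-7 carry like oxygens. The phenol precursor therefore has two equivalent ortho carbons (future C-4a/C-8) and can only give the 6-linked flavan.
- Stereochemistry, upper unit: C-3 of (+)-catechin becomes dihydrobenzofuran C-2 (S) with its own oxygen retained; the methine (R) arises by arylation of catechin C-2 with inversion.
- Stereochemistry, lower unit: C-2 of the flavan-3-one is benzylic, alpha to O-1 and alpha to the carbonyl, hence labile; a catalyst-controlled dynamic kinetic resolution hydrogenation sets (2S,3S).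

Key step: step 8

Assumption: the chromene, the flavan-3-ol and the flavan-3-one of the lower unit are carried as mixtures of epimers at the centres that the key step forms without control; these centres are left open in their SMILES.

Step 1
Reactants: 1 (+)-catechin
Product: 2 tetra-O-benzyl-(+)-catechin (the four phenols benzylated)
Conditions: BnBr (4.4 equiv), K2CO3, DMF, 0 °C to rt
Reagents that add atoms: benzyl bromide (BrCc1ccccc1)
Why: Williamson ether synthesis; the four phenols are alkylated under carbonate base in preference to the secondary C-3 alcohol, and no stereocentre is touched.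

Step 2
Reactants: 3 phloroglucinol dibenzyl ether
Product: 4 phloroglucinol dibenzyl triisopropylsilyl ether
Conditions: i-Pr3SiCl, imidazole, DMF, rt
Reagents that add atoms: triisopropylsilyl chloride (CC(C)[Si](Cl)(C(C)C)C(C)C)
Why: Phenol silylation; the bulky silyl ether later shields both ring carbons next to it and marks the oxygen that will become the lower pyran oxygen.

Step 3
Reactants: 2 tetra-O-benzyl-(+)-catechin; 4 phloroglucinol dibenzyl triisopropylsilyl ether
Product: 5 ring-opened adduct (triarylpropanol with one free phenol and the new R methine)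
Conditions: silyl ether in fourfold excess, CF3CO2H (10 equiv), (CF3)2CHOH–CH2Cl2 1:4, −20 to 0 °C
Reagents that add atoms: none
Why: Friedel–Crafts alkylation in which the acid heterolyses the benzylic C-2–O-1 bond of the pyran ring (a 4-alkoxybenzyl aryl ether, as in the acidolysis of p-methoxybenzyl ethers with an arene scavenger), and the cation should be captured by the only unshielded carbon of the silyl ether (between its two benzyloxy groups) on the face anti to the C-3 benzyl branch in the 1,3-allylic strain conformer, which gives the (1R) methine while the carbinol centre (now 2S) is untouched.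

Step 4
Reactants: 5 ring-opened adduct
Product: 6 aryl triflate (secondary alcohol free)
Conditions: PhNTf2 (1.2 equiv), Et3N, DMAP (cat.), CH2Cl2, 0 °C to rt
Reagents that add atoms: N-phenylbis(trifluoromethanesulfonimide) (O=S(=O)(N(c1ccccc1)S(=O)(=O)C(F)(F)F)C(F)(F)F)
Why: Phenol triflation; the phenoxide reacts with the mild triflyl donor far faster than the hindered secondary alcohol.

Step 5
Reactants: 6 aryl triflate
Product: 7 (2S)-2-[(R)-diarylmethyl]-4,6-bis(benzyloxy)-2,3-dihydrobenzofuran (silyl ether)
Conditions: Pd2(dba)3 (3 mol%), t-BuXPhos (8 mol%), K3PO4, toluene, 90 °C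
Reagents that add atoms: none
Why: Intramolecular Buchwald–Hartwig etherification (oxidative addition into the aryl triflate, alkoxide binding, C–O reductive elimination) closes the five-membered ring; the carbinol C–O bond is never broken, so the configuration is retained (S), and no leaving group is placed next to the diarylmethine.

Step 6
Reactants: 7 dihydrobenzofuran silyl ether
Product: 8 phenol (4-hydroxy-2,6-bis(benzyloxy)phenyl group on the methine)
Conditions: Bu4NF (1.2 equiv), AcOH (1.2 equiv), THF, 0 °C
Reagents that add atoms: none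
Why: Fluoride cleavage of the aryl silyl ether, buffered with acetic acid; this frees the one oxygen that is para to the methine.

Step 7
Reactants: 9 protocatechualdehyde dibenzyl ether; 10 (triphenylphosphoranylidene)acetaldehyde
Product: 11 (E)-3-[3,4-bis(benzyloxy)phenyl]prop-2-enal
Conditions: toluene, 80 °C
Reagents that add atoms: none
Why: Wittig reaction with the stabilised formyl ylide, which should give the E enal.

Step 8
Reactants: 8 phenol; 11 (E)-enal
Product: 14 2H-chromene of the lower unit (6-linked; both C-2 epimers), via benzodioxaborin 12 (not isolated), via ortho-quinone methide 13 (not isolated)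
Conditions: PhB(OH)2 (1.2 equiv), EtCO2H (0.3 equiv), enal (1.5 equiv), toluene, reflux (Dean–Stark)
Reagents that add atoms: none
Why: Phenylboronic acid condenses with the phenol and the aldehyde and delivers the aldehyde carbon to the ortho carbon within a boron template (C-4–C-4a bond), giving benzodioxaborin 12, which at reflux fragments to the vinylogous ortho-quinone methide 13 and regenerates the boronic acid; 13 then closes by thermal oxa-6π electrocyclisation, forming the O-1–C-2 bond. The closest known reaction type is the boronic acid-mediated chromene synthesis from phenols and enals. The one ring formed, the lower pyran, is thus closed in a pericyclic 6π mode after an intermolecular ortho-hydroxyalkylation. The new stereocentre C-2 is formed without control (both epimers are expected), which is accepted because C-2 becomes epimerisable in the later ketone and is set in step 11. The selectivity the step does need is positional: the phenol oxygen is para to the methine-bearing carbon and its two ortho carbons are equivalent and the only free positions of that ring, so only the 6-linked chromene can form, and the boron template keeps the enal away from the other electron-rich rings.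

Step 9
Reactants: 14 chromene
Product: 16 2,3-trans-flavan-3-ol of the lower unit (both antipodal series), via alkylborane 15 (not isolated)
Conditions: BH3·THF, THF, 0 °C to rt; then NaOH, H2O2, 0 °C
Reagents that add atoms: hydrogen peroxide (OO)
Why: Hydroboration–oxidation; boron should add to C-3 (styrene-type regiochemistry, distal to ring A) anti to the 2-aryl group and is replaced by OH with retention; the configuration formed here is erased in step 10.

Step 10
Reactants: 16 lower-unit alcohol mixture
Product: 17 flavan-3-one of the lower unit (both C-2 epimers)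
Conditions: Dess–Martin periodinane, wet CH2Cl2, rt; used at once
Reagents that add atoms: none
Why: Dess–Martin oxidation of the secondary alcohol under near-neutral conditions, as is usual for benzylated flavan-3-ols; all stereoisomers of the alcohol converge on one ketone.

Step 11
Reactants: 17 lower-unit ketone
Product: 18 octabenzyl ether of the target with the (2S,3S) lower unit
Conditions: H2 (10 atm), RuCl2(xylbinap)(daipen) (2 mol%; matched ligand pair, in the antipode chosen for 18), t-BuOK (0.2 equiv), i-PrOH–toluene, 25 °C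
Reagents that add atoms: none
Why: Proposed new method: t-BuOK equilibrates the two C-2 epimers of the ketone through the enolate (C-2–H is benzylic and alpha to both O-1 and the carbonyl), while the chiral ruthenium hydride–diamine catalyst reduces one epimer much faster by outer-sphere hydride/proton transfer to the carbonyl face anti to the 2-aryl group, so the (2S,3S) cis alcohol should result under catalyst control (whichever antipode of the complex delivers this isomer is taken); the closest known reaction type is the dynamic kinetic resolution hydrogenation of racemic 2-arylcycloalkanones and alpha-aryloxy ketones with RuCl2(diphosphine)(diamine)/t-BuOK, which gives cis-2-arylcycloalkanols.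

Step 12
Reactants: 18 octabenzyl ether
Product: 19 target CNP0161875.1
Conditions: H2 (1 atm), Pd(OH)2/C, THF–MeOH 1:1, rt
Reagents that add atoms: none
Why: Hydrogenolysis of the eight aryl benzyl ethers under mild conditions of the kind used for benzylated flavan-3-ol oligomers; no stereocentre is touched.

**Compound list**
1 | (+)-catechin, (2R,3S)-2-(3,4-dihydroxyphenyl)-3,4-dihydro-2H-chromene-3,5,7-triol | O[C@H]1Cc2c(O)cc(O)cc2O[C@@H]1c1ccc(O)c(O)c1 | starting material
2 | 5,7,3',4'-tetra-O-benzyl-(+)-catechin, (2R,3S)-5,7-bis(benzyloxy)-2-[3,4-bis(benzyloxy)phenyl]chroman-3-ol | O[C@H]1Cc2c(OCc3ccccc3)cc(OCc3ccccc3)cc2O[C@@H]1c1ccc(OCc2ccccc2)c(OCc2ccccc2)c1 | intermediate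
3 | 3,5-bis(benzyloxy)phenol | Oc1cc(OCc2ccccc2)cc(OCc2ccccc2)c1 | starting material
4 | [3,5-bis(benzyloxy)phenoxy]tri(propan-2-yl)silane | CC(C)[Si](Oc1cc(OCc2ccccc2)cc(OCc2ccccc2)c1)(C(C)C)C(C)C | intermediate
5 | (1R,2S)-1-[3,4-bis(benzyloxy)phenyl]-1-[2,6-bis(benzyloxy)-4-(triisopropylsilyloxy)phenyl]-3-[2,4-bis(benzyloxy)-6-hydroxyphenyl]propan-2-ol | O[C@H]([C@H](c1ccc(OCc2ccccc2)c(OCc2ccccc2)c1)c1c(OCc2ccccc2)cc(O[Si](C(C)C)(C(C)C)C(C)C)cc1OCc1ccccc1)Cc1c(O)cc(OCc2ccccc2)cc1OCc1ccccc1 | intermediate
6 | 3,5-bis(benzyloxy)-2-{(2S,3R)-3-[3,4-bis(benzyloxy)phenyl]-3-[2,6-bis(benzyloxy)-4-(triisopropylsilyloxy)phenyl]-2-hydroxypropyl}phenyl trifluoromethanesulfonate | O[C@H]([C@H](c1ccc(OCc2ccccc2)c(OCc2ccccc2)c1)c1c(OCc2ccccc2)cc(O[Si](C(C)C)(C(C)C)C(C)C)cc1OCc1ccccc1)Cc1c(OS(=O)(=O)C(F)(F)F)cc(OCc2ccccc2)cc1OCc1ccccc1 | intermediate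
7 | (2S)-4,6-bis(benzyloxy)-2-{(R)-[3,4-bis(benzyloxy)phenyl][2,6-bis(benzyloxy)-4-(triisopropylsilyloxy)phenyl]methyl}-2,3-dihydro-1-benzofuran | c1ccccc1COc1cc(OCc3ccccc3)c2c(c1)O[C@H]([C@H](c1ccc(OCc3ccccc3)c(OCc3ccccc3)c1)c1c(OCc3ccccc3)cc(O[Si](C(C)C)(C(C)C)C(C)C)cc1OCc1ccccc1)C2 | intermediate
8 | 3,5-bis(benzyloxy)-4-{(R)-[3,4-bis(benzyloxy)phenyl][(2S)-4,6-bis(benzyloxy)-2,3-dihydro-1-benzofuran-2-yl]methyl}phenol | c1ccccc1COc1cc(OCc3ccccc3)c2c(c1)O[C@H]([C@H](c1ccc(OCc3ccccc3)c(OCc3ccccc3)c1)c1c(OCc3ccccc3)cc(O)cc1OCc1ccccc1)C2 | intermediate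
9 | 3,4-bis(benzyloxy)benzaldehyde | O=Cc1ccc(OCc2ccccc2)c(OCc2ccccc2)c1 | starting material
10 | (triphenylphosphoranylidene)acetaldehyde | O=CC=P(c1ccccc1)(c1ccccc1)c1ccccc1 | starting material
11 | (2E)-3-[3,4-bis(benzyloxy)phenyl]prop-2-enal | O=C/C=C/c1ccc(OCc2ccccc2)c(OCc2ccccc2)c1 | intermediate
12 | 2-phenyl-4H-1,3,2-benzodioxaborin built on the lower ring of 8, carrying the (E)-2-[3,4-bis(benzyloxy)phenyl]ethenyl group at C-4 of the boron heterocycle (not isolated) | c1ccccc1COc1cc(OCc3ccccc3)c2c(c1)O[C@H]([C@H](c1ccc(OCc3ccccc3)c(OCc3ccccc3)c1)c1c(OCc3ccccc3)c4C(/C=C/c5ccc(OCc6ccccc6)c(OCc6ccccc6)c5)OB(c5ccccc5)Oc4cc1OCc1ccccc1)C2 | intermediate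
13 | vinylogous ortho-quinone methide: 3,5-bis(benzyloxy)-6-(3-arylprop-2-enylidene)cyclohexa-2,4-dien-1-one with the upper unit on C-4 (not isolated) | c1ccccc1COc1cc(OCc3ccccc3)c2c(c1)O[C@H]([C@H](c1ccc(OCc3ccccc3)c(OCc3ccccc3)c1)C1=C(OCc3ccccc3)C(=C/C=C/c5ccc(OCc6ccccc6)c(OCc6ccccc6)c5)C(=O)C=C1OCc1ccccc1)C2 | intermediate
14 | (2S)-4,6-bis(benzyloxy)-2-[(R)-[3,4-bis(benzyloxy)phenyl]{5,7-bis(benzyloxy)-2-[3,4-bis(benzyloxy)phenyl]-2H-chromen-6-yl}methyl]-2,3-dihydro-1-benzofuran, both epimers at chromene C-2 | c1ccccc1COc1cc(OCc3ccccc3)c2c(c1)O[C@H]([C@H](c1ccc(OCc3ccccc3)c(OCc3ccccc3)c1)c1c(OCc3ccccc3)c4C=CC(c5ccc(OCc6ccccc6)c(OCc6ccccc6)c5)Oc4cc1OCc1ccccc1)C2 | intermediate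
15 | C-3 alkylborane from hydroboration of 14, drawn as the monoalkylborane (not isolated) | c1ccccc1COc1cc(OCc3ccccc3)c2c(c1)O[C@H]([C@H](c1ccc(OCc3ccccc3)c(OCc3ccccc3)c1)c1c(OCc3ccccc3)c4CC(B)C(c5ccc(OCc6ccccc6)c(OCc6ccccc6)c5)Oc4cc1OCc1ccccc1)C2 | intermediate
16 | 5,7-bis(benzyloxy)-2-[3,4-bis(benzyloxy)phenyl]-6-{(R)-[3,4-bis(benzyloxy)phenyl][(2S)-4,6-bis(benzyloxy)-2,3-dihydro-1-benzofuran-2-yl]methyl}chroman-3-ol, 2,3-trans, mixture at C-2/C-3 | c1ccccc1COc1cc(OCc3ccccc3)c2c(c1)O[C@H]([C@H](c1ccc(OCc3ccccc3)c(OCc3ccccc3)c1)c1c(OCc3ccccc3)c4CC(O)C(c5ccc(OCc6ccccc6)c(OCc6ccccc6)c5)Oc4cc1OCc1ccccc1)C2 | intermediate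
17 | 5,7-bis(benzyloxy)-2-[3,4-bis(benzyloxy)phenyl]-6-{(R)-[3,4-bis(benzyloxy)phenyl][(2S)-4,6-bis(benzyloxy)-2,3-dihydro-1-benzofuran-2-yl]methyl}chroman-3-one, both C-2 epimers | c1ccccc1COc1cc(OCc3ccccc3)c2c(c1)O[C@H]([C@H](c1ccc(OCc3ccccc3)c(OCc3ccccc3)c1)c1c(OCc3ccccc3)c4CC(=O)C(c5ccc(OCc6ccccc6)c(OCc6ccccc6)c5)Oc4cc1OCc1ccccc1)C2 | intermediate
18 | (2S,3S)-5,7-bis(benzyloxy)-2-[3,4-bis(benzyloxy)phenyl]-6-{(R)-[3,4-bis(benzyloxy)phenyl][(2S)-4,6-bis(benzyloxy)-2,3-dihydro-1-benzofuran-2-yl]methyl}chroman-3-ol | c1ccccc1COc1cc(OCc3ccccc3)c2c(c1)O[C@H]([C@H](c1ccc(OCc3ccccc3)c(OCc3ccccc3)c1)c1c(OCc3ccccc3)c4C[C@H](O)[C@H](c5ccc(OCc6ccccc6)c(OCc6ccccc6)c5)Oc4cc1OCc1ccccc1)C2 | intermediate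
19 | CNP0161875.1, (2S,3S)-2-(3,4-dihydroxyphenyl)-6-{(R)-(3,4-dihydroxyphenyl)[(2S)-4,6-dihydroxy-2,3-dihydro-1-benzofuran-2-yl]methyl}-3,4-dihydro-2H-chromene-3,5,7-triol | Oc1cc(O)c2c(c1)O[C@H]([C@H](c1ccc(O)c(O)c1)c1c(O)cc3c(c1O)C[C@H](O)[C@H](c1ccc(O)c(O)c1)O3)C2 | target

**Totals**
Total step count: 12. Longest linear sequence: 10 steps (1, 3, 4, 5, 6, 8, 9, 10, 11, 12).

**Steps most likely to fail**

Step 11. The reduction may outrun the C-2 epimerisation, the catalyst may discriminate poorly between the carbonyl faces in the presence of the remote centres, or the base may degrade the sensitive ketone. Fallback, from 17 back to 18: reduce 17 with LiBH(s-Bu)3 in THF at −78 °C. Hydride adds anti to the 2-aryl group of each C-2 epimer, the standard substrate-controlled route from flavan-3-ones to 2,3-cis-flavan-3-ols. This should give 18 together with the lower-unit (2R,3R) diastereomer of 18 F1. The two are diastereomers and are separated by chromatography. F1 is oxidised back to 17 with Dess–Martin periodinane, equilibrated at C-2 with DBU and resubmitted.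

Step 3. The cation may attack a ring carbon next to the silyloxy group, may attack from the wrong face, may rearrange by 1,2-hydride shift from the carbinol carbon to the ketone, or may be consumed by self-alkylation of 2 through its own ring A. Fallback, from 3 (together with 2) back to 5: block the wrong positions instead of relying on steric bias. Bromination of 3 at both carbons ortho to the hydroxyl with NBS (2 equiv) and i-Pr2NH in CH2Cl2 (amine-directed ortho-bromination of phenols) gives 2,6-dibromo-3,5-bis(benzyloxy)phenol F2. Silylation with i-Pr3SiOTf and 2,6-lutidine gives its triisopropylsilyl ether F3, in which the carbon para to the silyloxy group is the only free activated position. The ring-opening alkylation of 2 under the conditions of step 3 can then only give the dibromo adduct F4. Treatment of F4 with n-BuLi in THF, held at −78 °C so that the aryllithium is protonated before the silyl group can migrate from oxygen to carbon, followed by a methanol quench, removes both bromines and gives 5. Two equivalents of n-BuLi are consumed by the OH groups and two effect the bromine–lithium exchange.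

Step 5. The palladium alkoxide of the hindered secondary alcohol may undergo beta-hydride elimination (ketone plus reduced arene), or the electron-rich aryl triflate may hydrolyse before oxidative addition. Fallback, from 6 back to 7: close the ring through an aryne instead of a metal catalyst. LiN(i-Pr)2 (3 equiv) in THF at −78 to −40 °C forms the alkoxide and removes the ring proton between the triflate and the neighbouring benzyloxy group. Loss of triflate gives the aryne F5 (as its lithium alkoxide). The tethered alkoxide adds to the aryne carbon that carried the triflate in a five-membered ring closure, the aryl anion ending ortho to a benzyloxy group. Protonation on work-up gives 7, again with the carbinol C–O bond intact.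

Further compounds
F1 | step 11 | (2R,3R)-lower-unit diastereomer of 18 | c1ccccc1COc1cc(OCc3ccccc3)c2c(c1)O[C@H]([C@H](c1ccc(OCc3ccccc3)c(OCc3ccccc3)c1)c1c(OCc3ccccc3)c4C[C@@H](O)[C@@H](c5ccc(OCc6ccccc6)c(OCc6ccccc6)c5)Oc4cc1OCc1ccccc1)C2
F2 | step 3 | 2,6-dibromo-3,5-bis(benzyloxy)phenol | Oc1c(Br)c(OCc2ccccc2)cc(OCc2ccccc2)c1Br
F3 | step 3 | [2,6-dibromo-3,5-bis(benzyloxy)phenoxy]tri(propan-2-yl)silane | CC(C)[Si](Oc1c(Br)c(OCc2ccccc2)cc(OCc2ccccc2)c1Br)(C(C)C)C(C)C
F4 | step 3 | (1R,2S)-1-[3,4-bis(benzyloxy)phenyl]-1-[2,6-bis(benzyloxy)-3,5-dibromo-4-(triisopropylsilyloxy)phenyl]-3-[2,4-bis(benzyloxy)-6-hydroxyphenyl]propan-2-ol | O[C@H]([C@H](c1ccc(OCc2ccccc2)c(OCc2ccccc2)c1)c1c(OCc2ccccc2)c(Br)c(O[Si](C(C)C)(C(C)C)C(C)C)c(Br)c1OCc1ccccc1)Cc1c(O)cc(OCc2ccccc2)cc1OCc1ccccc1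
F5 | step 5 | aryne from 6 (triflate and the adjacent ring hydrogen removed; transient, drawn as the free alcohol) | O[C@H]([C@H](c1ccc(OCc2ccccc2)c(OCc2ccccc2)c1)c1c(OCc2ccccc2)cc(O[Si](C(C)C)(C(C)C)C(C)C)cc1OCc1ccccc1)CC1=C(OCc2ccccc2)C=C(OCc2ccccc2)C#C1
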